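In a one-step world, where Q met E and nothing else moved, each Q would take one E and the end would be a subtraction; this flask has more steps, but I began my reckoning from that subtraction.

E 0.10 M; Q 4.00 equiv (fed, over 8.0 min); D 0.10 M; time 10 d

    Q + E → Q.E (k1 = 0.80 L mol⁻¹ h⁻¹)
    E ⇌ D (k2 = 0.63 h⁻¹)
    Q + D → Q.D (k3 = 0.18 L mol⁻¹ h⁻¹)
    Q.E ⇌ Q.D (k4 = 0.25 h⁻¹)

- Q is single-handed; E and D are mirror images of each other, charged as a racemate, each of them at the stated concentration
- the reaction counts as stopped when no species that holds the E and D together changes by six tenths of a point or more over the second half of the time
- run time (flask): 10 d
- the handed part of Q does not stay in what it makes, so the products of the two hands are mirror images too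

- the state of affairs at 10 d: stopped, and by what, or still going (Q has run out first / forward and back rates have come level / it is still moving / all of E has reacted)
- part of the E and D together gone at 10 d
- the Q.E standing at 10 d, as a percentage of the E and D together charged
- the Q.D standing at 10 d, as a percentage of the E and D together charged

1. Each capture spends one Q on one molecule of E or D, and the two interconversions spend none, so I reckoned the cover as 2.00, meaning the moles of Q charged per mole of E and D together charged. It stood above one, which made the substrate the limiting reagent in this flask.

2. In my first extreme both interconversions were frozen, and D, the slower hand, met at least 0.200 M of Q once the dosing ended, a pseudo-first-order half-life of at most 0.802 d. Because that is shorter than the time, I committed to a conversion of 100%, and the equal charges of E and D gave equal products.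

3. In my second extreme E and D mixed instantly while the products stayed frozen, so the rates of capture stood in the ratio 4.44, the selectivity factor, and Q.E took 81.6% of the product.

4. I expected the first product of the real flask to lean towards Q.E, but the comparison drifts, because the relaxation half-life of Q.E and Q.D by their interconversion alone, 0.0578 d, is shorter than the time, and the equilibrium constant of that interconversion is one. So I wrote 50.0% for Q.E and 50.0% for Q.D.

5. The forecast gave all of E has reacted, with conversion 100%, Q.E 50% and Q.D 50%, holding that “any early preference for Q.E is erased”.

The simulation of this flask gave all of E has reacted, with conversion 100%, Q.E 50.0% and Q.D 50.0%. The forecast stops holding with less Q: the answer for Q.D had moved by 5 points at 1.82 equiv, a cover of 0.910. The neighbour flask, with 1.00 equiv of Q, has a cover of 0.500, below one, so Q is the limiting reagent there and the cover puts each product at 25.0%; that neighbour flask ended with Q at 0% of its charge and Q.E at 25.0%.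

The numbers of this flask were drawn at random within sensible limits, and the outcome is calculated.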